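All runs were generated by integration for substances that don't exist; the scatter is artificial.

The meeting decided to plan E in this flask from one number read off the two earlier runs.

| flask | L | G | remark | time |
|---|---|---|---|---|
| autumn | 0.25 M | 0.475 M (fed, over 20 s) | run made earlier; the fed solution adds 0.10 times the starting volume |  |
| spring | 1 M | 0.475 M (fed, over 20 s) | run made earlier; the fed solution adds 0.10 times the starting volume |  |
| flask | 0.50 M | 0.475 M (fed, over 20 s) | the fed solution adds 0.10 times the starting volume | 25 min |

| run | time / min | L / % | E / % | X / % |
|---|---|---|---|---|
| autumn | 6.00 | 0 | 39.7 | 55.5 |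
| autumn | 12.0 | 0 | 39.4 | 54.9 |
| autumn | 20.0 | 0 | 39.1 | 55.4 |
| autumn | 25.0 | 1.0 | 40.2 | 55.5 |
| autumn | 30.0 | 0 | 39.8 | 54.5 |
| spring | 2.50 | 0.6 | 27.6 | 52.1 |
| spring | 5.00 | 0 | 29.2 | 54.2 |
| spring | 8.00 | 0 | 29.7 | 54.2 |
| spring | 15.0 | 0 | 28.7 | 54.3 |
| spring | 30.0 | 0 | 27.6 | 54.4 |

(scatter of a reading: 0.5 percentage points)

- percent here means L units held: one J counts as two
- what is said of E includes Z
- amounts are per litre of the starting volume; all of the dose is in the solution fed
- Z is a solid; its amount is given per volume of the solution
- what was read earlier has a scatter of 0.5 percentage points, one standard deviation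
- steps that have been proposed: Z <-> E; 2 L -> J; L <-> D; L <-> Q; L + G -> E; D -> X
- the reaction counts as stopped when no species that holds the L changes by six tenths of a point or more over the second half of the time

1. why nothing more happens at 25 min, or that something still does (forward and back rates have come level / all of L has reacted / it is still moving / G has run out first)
2. share of the L used up at 25 min
3. E at 25 min, in percent of the L charged
4. X at 25 min, in percent of the L charged

The first speaker reported that L reads 0 % in autumn at 6.00 min and 0 % in spring at 5.00 min, with X flat afterwards within the scatter, while E in spring reads from 27.6 % to 29.7 % over those later times. She noted that X averages 55.2 % in autumn and 54.3 % in spring, so she proposed to carry that share over.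

The second speaker argued that the rest of the L is E or J. E averages 39.6 % in autumn and 28.8 % in spring, which leaves J at 5.20 % and 16.9 %. The proposed steps make J go with L squared and E with L times G, so J over E should go as L over G. He therefore took mean G per L charged as the charge ratio less half the E made, which reads 1.70 in autumn and 0.331 in spring. J over E times that mean G reads 0.223 and 0.195. Their mean, 0.209, is the split number, a selectivity factor.

I reckoned the flask from it. The share outside X is 45.3 %. Full G at 0.950 per L gives E of 37.1 %. Putting that back lowers mean G to 0.764, and the second round gives 35.6 %.

The forecast says all of L has reacted, with conversion 100 %, E 35.2 % (from 33.5 % to 37 %) and X 55 % (from 53.5 % to 56.2 %): “X holds at about 55% whatever the L concentration”. My 35.6 % for E stands a little higher than its figure.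

The flask gives all of L has reacted, with conversion 100 %, E 35.5 % and X 55.2 %.

    Z ⇌ E, rate k1*(cs1 - [E]) while solid is left; crystals form when [E] > cs1 (solubility = 0.240 M, k = 4.00 /s)
    2 L → J (k = 0.0230 /M/s)
    L ⇌ D (K = 0.420, k = 0.0510 /s)
    L ⇌ Q (K = 1.50, k = 0.0790 /s)
    L + G → E (k = 0.140 /M/s)
    D → X (k = 0.860 /s)

In this flask, J of 9.23 % over E of 35.5 %, at a mean G of 0.772, gives a split number of 0.201. The neighbour charged with 1.2 M of L, at 0.396 equiv of G, ends with E 26.5 % and J 19.6 %, which gives 0.194. Striking the step from D to X out of this flask raises E from 35.5 % to 84.6 %, and striking the step from L to D, both ways, raises it to 82.4 %, so these two steps acting together hold E down in this flask. The neighbour charged with 1.2 M of G ends with X at 38.6 %, below the low end of the forecast's range for this flask, 53.5 %.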